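The route rests on cutting the C5–C6 bond of the cyclohexene ring (C1 = secondary carbinol, C2=C3, C4, C5 = tertiary carbinol carrying the chain, C6). The key step exploits the ring segment C1–C2=C3–C4–C5, oxygenated at both ends and cis at C2=C3: it is the carbon skeleton of a pyrylium ring, with C6 as its 2-methyl group. In one operation water opens the pyrylium ring to the (Z)-ene-1,5-dione and a chiral dinuclear zinc catalyst adds C6 to the C5 ketone, which builds the carbocycle, the C5–C6 bond and the C5 stereocentre. The precursor is 2-methyl-6-[(Z)-16-phenylhexadec-12-enyl]pyrylium tetrafluoroborate, made from 2,6-dimethyl-4-pyranone.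

Key step: step 6

Remarks on the chemistry
- Ring numbering used throughout: C1 = CH(OH) (C=O in 14), C2=C3, C4, C5 = C(OH)(chain), C6 = CH2 between C5 and C1; C1' = first chain carbon.
- Structure check: the target is the cis-1,3-diol, S at both carbinol carbons, with a (12Z)-16-phenylhexadec-12-enyl chain; ketol 14 is (5S). No structure needed correcting.
- Assumption: the sense of induction of the zinc catalyst in step 6 cannot be predicted with confidence. The route is written for the ligand enantiomer that proves to favour the (5S)-ketol; both mirror images are commercially available.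
- Amine catalysts are not used in step 6: primary amines convert pyrylium ions and their ene-diones into pyridinium salts, secondary amines into anilines.
- A boron-chelate syn reduction is not planned for 14: a boron bridge between the C1 carbonyl oxygen and the C5 hydroxyl cannot form inside the ring, and hydride delivery from the C5 oxygen would give the trans-diol. Step 7 is therefore catalyst-controlled.

Step 1
Reactants: 1 11-bromoundecan-1-ol
Product: 2 11-bromoundecanal
Conditions: PhI(OAc)2, 2,2,6,6-tetramethylpiperidin-1-oxyl (10 mol %), CH2Cl2, rt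
Reagents that add atoms: none
Why: Oxoammonium-mediated alcohol oxidation stops at the aldehyde and leaves the primary bromide untouched.

Step 2
Reactants: 3 1-bromo-4-phenylbutane
Product: 4 (4-phenylbutyl)triphenylphosphonium bromide
Conditions: PPh3, MeCN, reflux
Reagents that add atoms: triphenylphosphine, c1ccc(cc1)P(c1ccccc1)c1ccccc1
Why: SN2 quaternisation of triphenylphosphine by an unhindered primary bromide is a reliable way to a Wittig salt.

Step 3
Reactants: 4 (4-phenylbutyl)triphenylphosphonium bromide; 2 11-bromoundecanal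
Product: 6 [(4Z)-15-bromopentadec-4-en-1-yl]benzene, via phosphorus ylide 5 (not isolated)
Conditions: NaN(SiMe3)2, THF, −78 to 0 °C; then 2, −78 °C to rt
Reagents that add atoms: none
Why: Wittig olefination with a non-stabilised ylide under lithium-free conditions runs under kinetic control through the cis-oxaphosphetane and should give the Z-alkene, the ylide adding to the aldehyde at −78 °C far faster than it is alkylated by the primary bromide.

Step 4
Reactants: 7 2,6-dimethyl-4H-pyran-4-one; 6 [(4Z)-15-bromopentadec-4-en-1-yl]benzene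
Product: 9 2-methyl-6-[(12Z)-16-phenylhexadec-12-en-1-yl]-4H-pyran-4-one, via lithium dienolate 8 (not isolated)
Conditions: 7 (2.5 equiv), LiN(i-Pr)2 (2.3 equiv), THF, −78 °C; then 6, DMPU, Bu4NI (10 mol %), −78 to 0 °C
Reagents that add atoms: none
Why: Lateral (vinylogous) deprotonation of one 2-methyl group gives the extended dienolate 8, which is C-alkylated at its exocyclic carbon in an SN2 enolate alkylation, iodide exchange and DMPU raising the rate and the excess of 8 suppressing double alkylation.

Step 5
Reactants: 9 2-methyl-6-[(12Z)-16-phenylhexadec-12-en-1-yl]-4H-pyran-4-one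
Product: 11 2-methyl-6-[(12Z)-16-phenylhexadec-12-en-1-yl]pyrylium tetrafluoroborate, via 4H-pyran-4-ol 10 (not isolated)
Conditions: i-Bu2AlH, CH2Cl2, −78 °C; then 48% aq. HBF4, Et2O, 0 °C
Reagents that add atoms: tetrafluoroboric acid, [H+].F[B-](F)(F)F
Why: 1,2-Reduction of the vinylogous ester carbonyl gives pyranol 10 (as its aluminium alkoxide), which loses water on acidification because the cation formed is the aromatic pyrylium ion (reduction–dehydration route to 4-unsubstituted pyrylium salts), the isolated Z-alkene being inert to both reagents at these temperatures.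

Step 6
Reactants: 11 2-methyl-6-[(12Z)-16-phenylhexadec-12-en-1-yl]pyrylium tetrafluoroborate
Product: 14 (5S)-5-hydroxy-5-[(12Z)-16-phenylhexadec-12-en-1-yl]cyclohex-2-en-1-one, via 2H-pyran-2-ol 12 (not isolated), via (Z)-ene-1,5-dione 13 (not isolated)
Conditions: sat. aq. NaHCO3, CH2Cl2, 0 °C; organic phase dried (Na2SO4), solvent exchanged for THF (4 Å MS); then enantiopure 2,6-bis{[2-(hydroxydiphenylmethyl)pyrrolidin-1-yl]methyl}-4-methylphenol (10 mol %, the enantiomer favouring the (5S)-ketol), Et2Zn (20 mol %), THF, −20 °C; pH 7 phosphate buffer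
Reagents that add atoms: water, O
Why: Proposed new method: water adds to the chain-bearing α-carbon of cation 11 (bicarbonate takes the proton) to give pyranol 12, which undergoes 6π-electrocyclic ring opening and tautomerisation to the (Z)-ene-1,5-dione 13; the dinuclear zinc alkoxide then binds the C1 and C5 carbonyl oxygens on its two metal centres, turns the methyl ketone into its zinc enolate at C6 and lets C6 add to the activated C5 ketone, which forms the C5–C6 bond. The closest known reactions are the hydroxide-induced recyclisation of 2-methylpyrylium salts to phenols, which passes through such an ene-dione and its aldol ketol, and direct asymmetric aldol additions of methyl ketones, α,β-unsaturated ones included, under dinuclear zinc alkoxide catalysis; an enantioselective ketone-acceptor cyclisation of a pyrylium-derived ene-dione has not been shown. The carbocycle closes in a 6-(enolendo)-exo-trig mode, which is possible only because the C2=C3 bond is inherited cis from the heterocycle and is held cisoid by two-point binding to the catalyst. C5 is the only new stereocentre and is set by catalyst control, the chiral pocket of the zinc complex exposing one face of the bound C5 carbonyl to C6, with no substrate element taking part. The step needs enolisation at the methyl carbon C6 and not at C1', which the unhindered primary position and the higher electrophilicity of the non-conjugated C5 ketone over the C1 enone carbonyl should secure, and it needs arrest at the ketol, which the aprotic, weakly basic medium at −20 °C and the neutral quench should secure, since acid returns 13 to the pyrylium ion and hot alkali dehydrates 14 to the 3-alkylphenol. Amine catalysts are left out on purpose, because primary amines convert pyrylium ions and their ene-diones into N-substituted pyridinium salts and secondary amines into anilines, which would consume the catalyst.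

Step 7
Reactants: 14 (5S)-5-hydroxy-5-[(12Z)-16-phenylhexadec-12-en-1-yl]cyclohex-2-en-1-one
Product: 15 (1S,3S)-1-[(12Z)-16-phenylhexadec-12-en-1-yl]cyclohex-4-ene-1,3-diol
Conditions: (R)-1-methyl-3,3-diphenyltetrahydro-1H,3H-pyrrolo[1,2-c][1,3,2]oxazaborole (20 mol %), catecholborane, toluene, −78 °C; then MeOH, aq. NaOH
Reagents that add atoms: none
Why: Corey–Bakshi–Shibata reduction with the (R)-oxazaborolidine treats the C2=C3 side as the large group and delivers hydride to the Re face of C1 (1,2-reduction), which sets C1 as S and hence cis to the C5 hydroxyl by catalyst control; this is also the face anti to the C5 hydroxyl that a bulky reductant should prefer, and catecholborane carries no second hydride for a trans-selective delivery from the C5 oxygen.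

Compound list
1 | 11-bromoundecan-1-ol | OCCCCCCCCCCCBr | starting material
2 | 11-bromoundecanal | O=CCCCCCCCCCCBr | intermediate
3 | 1-bromo-4-phenylbutane | BrCCCCc1ccccc1 | starting material
4 | (4-phenylbutyl)triphenylphosphonium bromide | [Br-].c1ccc(cc1)CCCC[P+](c1ccccc1)(c1ccccc1)c1ccccc1 | intermediate
5 | triphenyl(4-phenylbutylidene)-λ5-phosphane (ylide) | c1ccc(cc1)CCCC=P(c1ccccc1)(c1ccccc1)c1ccccc1 | intermediate (not isolated)
6 | [(4Z)-15-bromopentadec-4-en-1-yl]benzene | BrCCCCCCCCCC/C=C\CCCc1ccccc1 | intermediate
7 | 2,6-dimethyl-4H-pyran-4-one | CC1=CC(=O)C=C(C)O1 | starting material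
8 | lithium 2-methyl-6-methylidene-6H-pyran-4-olate | [Li+].[O-]C1=CC(=C)OC(C)=C1 | intermediate (not isolated)
9 | 2-methyl-6-[(12Z)-16-phenylhexadec-12-en-1-yl]-4H-pyran-4-one | CC1=CC(=O)C=C(CCCCCCCCCCC/C=C\CCCc2ccccc2)O1 | intermediate
10 | 2-methyl-6-[(12Z)-16-phenylhexadec-12-en-1-yl]-4H-pyran-4-ol (racemic, formed as its aluminium alkoxide) | CC1=CC(O)C=C(CCCCCCCCCCC/C=C\CCCc2ccccc2)O1 | intermediate (not isolated)
11 | 2-methyl-6-[(12Z)-16-phenylhexadec-12-en-1-yl]pyrylium tetrafluoroborate | Cc1cccc(CCCCCCCCCCC/C=C\CCCc2ccccc2)[o+]1.F[B-](F)(F)F | intermediate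
12 | 6-methyl-2-[(12Z)-16-phenylhexadec-12-en-1-yl]-2H-pyran-2-ol (racemic) | CC1=CC=CC(O)(CCCCCCCCCCC/C=C\CCCc2ccccc2)O1 | intermediate (not isolated)
13 | (3Z,18Z)-22-phenyldocosa-3,18-diene-2,6-dione | CC(=O)/C=C\CC(=O)CCCCCCCCCCC/C=C\CCCc1ccccc1 | intermediate (not isolated)
14 | (5S)-5-hydroxy-5-[(12Z)-16-phenylhexadec-12-en-1-yl]cyclohex-2-en-1-one | O=C1C=CC[C@@](O)(CCCCCCCCCCC/C=C\CCCc2ccccc2)C1 | intermediate
15 | (1S,3S)-1-[(12Z)-16-phenylhexadec-12-en-1-yl]cyclohex-4-ene-1,3-diol | O[C@@H]1C=CC[C@@](O)(CCCCCCCCCCC/C=C\CCCc2ccccc2)C1 | target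

Total step count: 7
Longest linear sequence: 6 steps (steps 1, 3, 4, 5, 6, 7)

Steps most likely to fail

1. Step 6.
- What may go wrong: deprotonation at the doubly activated C4 methylene may tie the zinc catalyst up as an unreactive dienolate, so that turnover stalls. The ene-dione may isomerise from Z to E before it cyclises. The catalyst may discriminate the two faces of the C5 ketone poorly, or retro-aldol and re-addition may erode the enantiopurity. Water may be lost from the ketol with aromatisation.
- Fallback with known chemistry, setting out from phosphonium salt 4 and returning to the route at 14. Commercial 12-bromododecan-1-ol is oxidised as in step 1 to 12-bromododecanal F1, and ylide 5 (from 4, as in step 3) converts it into [(4Z)-16-bromohexadec-4-en-1-yl]benzene F2. Magnesium in THF gives [(12Z)-16-phenylhexadec-12-en-1-yl]magnesium bromide F3, which adds to 3-ethoxycyclohex-2-en-1-one; dilute HCl then unmasks 3-[(12Z)-16-phenylhexadec-12-en-1-yl]cyclohex-2-en-1-one F4 (Stork–Danheiser sequence). Copper-catalysed enantioselective conjugate borylation (CuCl, NaOt-Bu, (R,R)-2,3-bis(tert-butylmethylphosphino)quinoxaline or its mirror image as required, bis(pinacolato)diboron, MeOH, THF) should give (3R)-3-[(12Z)-16-phenylhexadec-12-en-1-yl]-3-(4,4,5,5-tetramethyl-1,3,2-dioxaborolan-2-yl)cyclohexan-1-one F5. NaBO3·4H2O oxidises the C–B bond with retention to (3S)-3-hydroxy-3-[(12Z)-16-phenylhexadec-12-en-1-yl]cyclohexan-1-one F6. N-(Trimethylsilyl)imidazole caps the tertiary hydroxyl to give (3S)-3-[(12Z)-16-phenylhexadec-12-en-1-yl]-3-[(trimethylsilyl)oxy]cyclohexan-1-one F7. Kinetic enolisation away from the quaternary carbon (LiN(i-Pr)2, Me3SiCl, THF, −78 °C) gives trimethyl({(5S)-5-[(12Z)-16-phenylhexadec-12-en-1-yl]-5-[(trimethylsilyl)oxy]cyclohex-1-en-1-yl}oxy)silane F8. Saegusa–Ito oxidation (Pd(OAc)2, MeCN) gives (5S)-5-[(12Z)-16-phenylhexadec-12-en-1-yl]-5-[(trimethylsilyl)oxy]cyclohex-2-en-1-one F9; dehydrogenation is possible only on this side because the carbinol carbon carries no hydrogen. K2CO3 in MeOH then removes the silyl group and delivers 14.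

2. Step 7.
- What may go wrong: substrate bias may override the catalyst and give mainly the trans-diol, either by axial hydride attack on the face of an axial C5 hydroxyl or by hydride delivery from a borylated C5 oxygen. Conjugate reduction may also compete.
- Fallback, setting out from 14 and returning at 15: the trans-diol is made on purpose and C1 is inverted. Hydroxyl-directed reduction with Me4NBH(OAc)3 (MeCN–AcOH, −20 °C) delivers hydride from the C5 oxygen to the same face and should give (1S,3R)-1-[(12Z)-16-phenylhexadec-12-en-1-yl]cyclohex-4-ene-1,3-diol F10. Mitsunobu esterification of the secondary allylic hydroxyl (4-nitrobenzoic acid, PPh3, diisopropyl azodicarboxylate, THF, 0 °C) inverts C1 and should give (1S,5S)-5-hydroxy-5-[(12Z)-16-phenylhexadec-12-en-1-yl]cyclohex-2-en-1-yl 4-nitrobenzoate F11, the tertiary hydroxyl staying free. K2CO3 in MeOH then releases 15.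

3. Step 4.
- What may go wrong: the SN2 reaction of the unactivated bromide may be slower than self-condensation of the lithiated pyranone on warming, and proton exchange between product and dienolate may lead to double alkylation.
- Fallback, setting out from 6 and returning at 9: the pyranone ring is built instead of alkylated. Alkylation of diethyl malonate with 6 (NaH, THF–DMF) gives diethyl 2-[(11Z)-15-phenylpentadec-11-en-1-yl]propanedioate F12. Krapcho dealkoxycarbonylation (LiCl, wet DMSO, 150 °C) gives ethyl (13Z)-17-phenylheptadec-13-enoate F13. Claisen acylation of the dianion of pentane-2,4-dione (NaH, then n-BuLi, THF, 0 °C) with this ester gives (18Z)-22-phenyldocos-18-ene-2,4,6-trione F14. Acid-catalysed cyclodehydration (TsOH, toluene, reflux with removal of water) closes the 4-pyranone 9.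

Further compounds
F1 | step 6 | 12-bromododecanal | O=CCCCCCCCCCCCBr
F2 | step 6 | [(4Z)-16-bromohexadec-4-en-1-yl]benzene | BrCCCCCCCCCCC/C=C\CCCc1ccccc1
F3 | step 6 | [(12Z)-16-phenylhexadec-12-en-1-yl]magnesium bromide | Br[Mg]CCCCCCCCCCC/C=C\CCCc1ccccc1
F4 | step 6 | 3-[(12Z)-16-phenylhexadec-12-en-1-yl]cyclohex-2-en-1-one | O=C1C=C(CCCCCCCCCCC/C=C\CCCc2ccccc2)CCC1
F5 | step 6 | (3R)-3-[(12Z)-16-phenylhexadec-12-en-1-yl]-3-(4,4,5,5-tetramethyl-1,3,2-dioxaborolan-2-yl)cyclohexan-1-one | O=C1CCC[C@@](B2OC(C)(C)C(C)(C)O2)(CCCCCCCCCCC/C=C\CCCc3ccccc3)C1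
F6 | step 6 | (3S)-3-hydroxy-3-[(12Z)-16-phenylhexadec-12-en-1-yl]cyclohexan-1-one | O=C1CCC[C@@](O)(CCCCCCCCCCC/C=C\CCCc2ccccc2)C1
F7 | step 6 | (3S)-3-[(12Z)-16-phenylhexadec-12-en-1-yl]-3-[(trimethylsilyl)oxy]cyclohexan-1-one | O=C1CCC[C@@](O[Si](C)(C)C)(CCCCCCCCCCC/C=C\CCCc2ccccc2)C1
F8 | step 6 | trimethyl({(5S)-5-[(12Z)-16-phenylhexadec-12-en-1-yl]-5-[(trimethylsilyl)oxy]cyclohex-1-en-1-yl}oxy)silane | C[Si](C)(C)OC1=CCC[C@@](O[Si](C)(C)C)(CCCCCCCCCCC/C=C\CCCc2ccccc2)C1
F9 | step 6 | (5S)-5-[(12Z)-16-phenylhexadec-12-en-1-yl]-5-[(trimethylsilyl)oxy]cyclohex-2-en-1-one | O=C1C=CC[C@@](O[Si](C)(C)C)(CCCCCCCCCCC/C=C\CCCc2ccccc2)C1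
F10 | step 7 | (1S,3R)-1-[(12Z)-16-phenylhexadec-12-en-1-yl]cyclohex-4-ene-1,3-diol | O[C@H]1C=CC[C@@](O)(CCCCCCCCCCC/C=C\CCCc2ccccc2)C1
F11 | step 7 | (1S,5S)-5-hydroxy-5-[(12Z)-16-phenylhexadec-12-en-1-yl]cyclohex-2-en-1-yl 4-nitrobenzoate | O=C(O[C@@H]1C=CC[C@@](O)(CCCCCCCCCCC/C=C\CCCc2ccccc2)C1)c1ccc(cc1)[N+](=O)[O-]
F12 | step 4 | diethyl 2-[(11Z)-15-phenylpentadec-11-en-1-yl]propanedioate | CCOC(=O)C(CCCCCCCCCC/C=C\CCCc1ccccc1)C(=O)OCC
F13 | step 4 | ethyl (13Z)-17-phenylheptadec-13-enoate | CCOC(=O)CCCCCCCCCCCC/C=C\CCCc1ccccc1
F14 | step 4 | (18Z)-22-phenyldocos-18-ene-2,4,6-trione | CC(=O)CC(=O)CC(=O)CCCCCCCCCCC/C=C\CCCc1ccccc1
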